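I begin with what a flask can leave over. A percentage of Q counts all its forms, free or not, so Q may hold J, and as a working guess for 40 h and no longer I count 2 J for each Q. That gives a scale for my reckoning, not a ceiling on Q, of 60.0% of the G charged at 1.20 equiv and 20.0% in autumn, while for noon, at 3.60 equiv, I take the whole G charged as the scale.

| flask | G | J | remark | time |
|---|---|---|---|---|
| beta | 0.40 M | 0.33 equiv | run made earlier |  |
| zeta | 0.40 M | 3.2 equiv | run made earlier |  |
| delta | 0.26 M | 1.2 equiv | run made earlier |  |
| noon | 0.25 M | 3.60 equiv |  | 40 h |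
| dawn | 0.40 M | 1.20 equiv |  | 40 h |
| autumn | 0.10 M | 0.400 equiv |  | 40 h |
| dusk | 0.80 M | 1.20 equiv |  | 40 h |
| winter | 1.2 M | 1.20 equiv |  | 40 h |

| run | time / h | Q / % |
|---|---|---|
| beta | 5.00 | 4 |
| beta | 10.0 | 0 |
| beta | 15.0 | 3 |
| beta | 20.0 | 6 |
| beta | 25.0 | 4 |
| beta | 30.0 | 9 |
| zeta | 2.00 | 2 |
| zeta | 5.00 | 3 |
| zeta | 10.0 | 8 |
| zeta | 15.0 | 20 |
| zeta | 20.0 | 29 |
| zeta | 30.0 | 52 |
| delta | 2.50 | 0 |
| delta | 8.00 | 4 |
| delta | 12.0 | 2 |
| delta | 20.0 | 10 |
| delta | 30.0 | 19 |

(readings scatter by 2 percentage points)

- a reading or a percentage of Q counts all its forms, free or not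

1. all flasks from highest to lowest amount of Q, in percent of the G charged, at 40 h (noon / dawn / autumn / dusk / winter)
2. the amount of Q, in percent of the G charged of the flask you put first, at 40 h
3. the amount of Q, in percent of the G charged of the flask you put last, at 40 h

Then comes the pace. Zeta, with cJ at 1.28 M, climbs from 8% at 10.0 h to 29% at 20.0 h, roughly as the square of the time, so something seems to build up first. Beta, with less J, stays low, so I scale the pace with cJ. I therefore carry one number, the reach: the logarithm of the inverse of the fraction of G unconverted in zeta at its last reading, 0.734, multiplied by a flask's cJ over zeta's and by the square of its time over zeta's. In my reckoning Q then bends exponentially towards that scale, with reach over scale as the exponent, as an interpolation for 40 h and not as a limit on what Q reaches later.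

Noon has a reach of 0.917, which gives 60.0%. Winter, with 1.47, has more reach but a lower scale and gives 54.8%, less than noon. Dusk gives 48.3%, dawn 33.5% and autumn 3.69%.

The forecast differs from me in first place: it gives winter > noon > dusk > dawn > autumn, with 60% and 3%, and says “the cause of the lag remains unclear”.

The flasks give noon > winter > dusk > dawn > autumn, with 59.9% first and 5.66% last.

    G ⇌ X (K = 1.55, k = 9.28 × 10⁻⁴ min⁻¹)
    J → E (k = 7.96 × 10⁻⁴ min⁻¹)
    X + E → Q (k = 0.00245 L mol⁻¹ min⁻¹)
    J + Q ⇌ D, settled at all times (K = 97.4 L mol⁻¹)

In noon, Q is made from X and E, and the passing of J into E has 23% of its turnover up to the asked time behind it by 4.00 h, a larger share than the 6.2% that the passing of X + E into Q has by 8.00 h, while the passing of G into X has 73% of its turnover behind it by 20.0 h. The reach gave noon 60.0% against 59.9%, and for a neighbour of noon charged with 0.062 M of G it gives 20.4%, where that flask holds 27.4%.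

(The readings stem from a simulated flask on assumed constants, noise included.)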